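**Plan**

Cuts: the three aryl O–S bonds (O7, O3', O4') and the O3–acetyl bond are cut first. Next comes C3–C4 of the pyranone (ring C), then the O1–C2 ether bond. This leaves a phloroglucinaldehyde (ring A) and an arylacetic acid (ring B).
Enabling feature: C3 and C4 are neighbouring carbons of ring C and each bears oxygen (the ester oxygen on C3, the carbonyl oxygen on C4). Each therefore maps back onto a formyl carbon, and the bond between them onto an acyl-anion addition.
Forward order: rings A and B are purchased and joined through O1–C2 by phenoxide displacement. Ring C closes last through C3–C4, and oxidation flattens it to the flavonol. O3-acetylation, debenzylation and three sulfations follow.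
Stereochemistry: the target has no stereocentre. C2 (from step 2) and C3 (from step 7) are transient, are carried as racemates and are erased in step 8.

Key step: step 7

Assumption: the target SMILES holds no stereocentre and no stereogenic double bond, so the achiral compound itself meets the call for a single enantiomer; chiral intermediates are racemic with one enantiomer drawn.
Assumption: the sulfates are delivered as the hydrogen sulfates drawn; because aryl hydrogen sulfates hydrolyse on storage, the acid form is released from its pyridinium salt only at the very end by cold cation exchange.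

**Step 1**
Reactants: 1 3,4-dihydroxyphenylacetic acid; 2 benzyl bromide
Product: 3 benzyl 2-[3,4-bis(benzyloxy)phenyl]acetate
Conditions: BnBr (3.3 equiv), K2CO3, DMF, 60 °C, N2
Reagents that add atoms: benzyl bromide, BrCc1ccccc1
Why: Williamson etherification of both catechol oxygens together with SN2 alkylation of the carboxylate caps all three acidic sites in one operation, so no separate esterification is needed.

**Step 2**
Reactants: 3 benzyl 2-[3,4-bis(benzyloxy)phenyl]acetate
Product: 5 benzyl 2-bromo-2-[3,4-bis(benzyloxy)phenyl]acetate (racemic), via lithium enolate 4 (not isolated)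
Conditions: LiHMDS, THF, −78 °C; cannulated into NBS, THF, −78 °C; aq NH4Cl; used crude
Reagents that add atoms: N-bromosuccinimide, O=C1CCC(=O)N1Br
Why: Electrophilic α-bromination of a preformed ester enolate should place bromine only on the benzylic α-carbon, and it avoids radical conditions (attack on the benzyl ether CH2 groups) and free NBS at higher temperature (ring bromination); the new centre is racemic.

**Step 3**
Reactants: 6 2,4,6-trihydroxybenzaldehyde; 2 benzyl bromide
Product: 7 2,4-bis(benzyloxy)-6-hydroxybenzaldehyde
Conditions: BnBr (2.05 equiv), K2CO3, DMF, rt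
Reagents that add atoms: benzyl bromide, BrCc1ccccc1
Why: In this regioselective Williamson etherification the 4-OH and one ortho OH react, after which the last ortho OH is held in a hydrogen bond to the formyl oxygen and resists alkylation at two equivalents of halide.

**Step 4**
Reactants: 5 benzyl 2-bromo-2-[3,4-bis(benzyloxy)phenyl]acetate; 7 2,4-bis(benzyloxy)-6-hydroxybenzaldehyde
Product: 8 benzyl 2-[3,5-bis(benzyloxy)-2-formylphenoxy]-2-[3,4-bis(benzyloxy)phenyl]acetate (racemic)
Conditions: K2CO3, DMF, rt
Reagents that add atoms: none
Why: SN2 displacement (Williamson type) of the doubly activated benzylic α-bromo ester by the phenoxide forms O1–C2 at room temperature, which is mild enough to keep the acidic C2–H from closing onto the ortho formyl group by aldol addition; C2 stays racemic.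

**Step 5**
Reactants: 8 benzyl 2-[3,5-bis(benzyloxy)-2-formylphenoxy]-2-[3,4-bis(benzyloxy)phenyl]acetate
Product: 9 2-[3,5-bis(benzyloxy)-2-(hydroxymethyl)phenoxy]-2-[3,4-bis(benzyloxy)phenyl]ethan-1-ol (racemic)
Conditions: LiAlH4, THF, 0 °C; water/Rochelle salt work-up; Et3N-washed silica
Reagents that add atoms: none
Why: Exhaustive LiAlH4 reduction brings ester and aldehyde to the same alcohol level, so the ester need not be stopped at the aldehyde stage next to a free aromatic aldehyde.

**Step 6**
Reactants: 9 2-[3,5-bis(benzyloxy)-2-(hydroxymethyl)phenoxy]-2-[3,4-bis(benzyloxy)phenyl]ethan-1-ol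
Product: 10 2,4-bis(benzyloxy)-6-{1-[3,4-bis(benzyloxy)phenyl]-2-oxoethoxy}benzaldehyde (racemic)
Conditions: Dess–Martin periodinane (2.4 equiv), NaHCO3, CH2Cl2, 0 °C to rt; used at once
Reagents that add atoms: none
Why: A double Dess–Martin oxidation under bicarbonate buffer raises both primary carbinols to formyl groups without acid (the trialkoxybenzyl alcohol ionises easily) and without amine base (the C2–H of the product is labile).

**Step 7**
Reactants: 10 2,4-bis(benzyloxy)-6-{1-[3,4-bis(benzyloxy)phenyl]-2-oxoethoxy}benzaldehyde
Product: 12 trans-5,7,3',4'-tetra-O-benzyltaxifolin (racemic), via enaminol 11 (not isolated)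
Conditions: 2-(pentafluorophenyl)-6,7-dihydro-5H-pyrrolo[2,1-c][1,2,4]triazol-2-ium tetrafluoroborate (20 mol %), i-Pr2NEt (20 mol %), CH2Cl2 (0.01 M), Ar, 25–40 °C
Reagents that add atoms: none
Why: Proposed new method: the triazolylidene adds reversibly to the aromatic formyl group of 10, proton transfer gives enaminol 11 (the acyl anion equivalent at C4), this carbon attacks the aliphatic formyl carbon C3 in a 6-exo-trig closure of ring C, and collapse of the alkoxide expels the carbene to leave the C4 ketone and the C3 carbinol. The closest known reaction types are the carbene-catalysed intramolecular crossed aldehyde–ketone benzoin of 2-(2-oxoalkoxy)benzaldehydes to 3-hydroxychroman-4-ones and the carbene-catalysed cyclisation of aliphatic dialdehydes to cyclic acyloins; the pairing of an aryl aldehyde with an α-aryloxy aldehyde has not been shown. The new C3 centre is set relative to C2 by a chair-like transition state with the C2 aryl group equatorial, and amine-mediated equilibration through the enediol should funnel the product to the diequatorial trans isomer, although both centres vanish in step 8. The step needs the carbene to activate the aromatic and not the aliphatic formyl group, because an enaminol at C3 would carry the aryloxide O1 as an α-leaving group and would collapse by internal redox to an aryl arylacetate that cannot re-enter the route. The substrate secures this through its fully branched C2 (aryl plus aryloxy), which crowds the carbene adduct of the aliphatic aldehyde and makes that carbonyl a strong acceptor, the role that α-branched α-heteroatom aldehydes play in triazolium-catalysed cross-benzoin reactions, while aryl conjugation and the ortho oxygens favour adduct and enaminol formation at C4. The six-membered tether and the high dilution hold back dimerisation, and the acidic N-C6F5 azolium salt needs only a tertiary amine as base, which limits enolisation at C2.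

**Step 8**
Reactants: 12 trans-5,7,3',4'-tetra-O-benzyltaxifolin
Product: 14 5,7,3',4'-tetra-O-benzylquercetin, via dione 13 (not isolated)
Conditions: Dess–Martin periodinane (1.2 equiv), CH2Cl2, 0 °C to rt; aq NaHCO3/Na2S2O3 wash
Reagents that add atoms: none
Why: Dess–Martin oxidation of the α-hydroxy ketone gives 1,2-dione 13, whose acidic benzylic C2–H shifts to O3 under the driving force of forming the aromatic 4-pyranone, so C2 and C3 become sp2 and any cis isomer or 3-keto-4-ol carried from step 7 converges on 14.

**Step 9**
Reactants: 14 5,7,3',4'-tetra-O-benzylquercetin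
Product: 15 3-O-acetyl-5,7,3',4'-tetra-O-benzylquercetin
Conditions: Ac2O, pyridine, DMAP (cat.), CH2Cl2, 0 °C to rt
Reagents that add atoms: acetic anhydride, CC(=O)OC(C)=O
Why: Pyridine/DMAP-catalysed O-acylation meets a single free hydroxyl group, the 3-OH, because all four phenols are still benzylated.

**Step 10**
Reactants: 15 3-O-acetyl-5,7,3',4'-tetra-O-benzylquercetin
Product: 16 quercetin 3-acetate
Conditions: H2 (1 atm), 10% Pd/C, THF–EtOAc, rt
Reagents that add atoms: none
Why: Catalytic hydrogenolysis cleaves the four aryl benzyl ethers under neutral conditions, and the alcohol-free solvent protects the activated enol-type acetate from transesterification.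

**Step 11**
Reactants: 16 quercetin 3-acetate
Product: 18 target, via pyridinium salt 17 (not isolated)
Conditions: SO3·pyridine (9 equiv), DMF, 25–40 °C; H2O, 0 °C; Sephadex LH-20; Dowex 50W (H+), H2O, 4 °C; freeze-drying
Reagents that add atoms: sulfur trioxide–pyridine complex, O=S(=O)([O-])[n+]1ccccc1
Why: O-sulfation of phenols with an amine–SO3 complex follows nucleophilicity, so 7-OH, 4'-OH and 3'-OH should react while the 5-OH, locked in a six-membered hydrogen bond to the C4 carbonyl, is spared near ambient temperature as is usual in flavonoid sulfation, and cold cation exchange then releases the acid form.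

**Compound list**

1 | 3,4-dihydroxyphenylacetic acid | O=C(O)Cc1ccc(O)c(O)c1 | starting material
2 | benzyl bromide | BrCc1ccccc1 | starting material
3 | benzyl 2-[3,4-bis(benzyloxy)phenyl]acetate | O=C(Cc1ccc(OCc2ccccc2)c(OCc2ccccc2)c1)OCc1ccccc1 | intermediate
4 | lithium enolate of 3 (not isolated) | [Li+].[O-]C(OCc1ccccc1)=Cc1ccc(OCc2ccccc2)c(OCc2ccccc2)c1 | intermediate
5 | benzyl 2-bromo-2-[3,4-bis(benzyloxy)phenyl]acetate (racemic, one enantiomer drawn) | O=C(OCc1ccccc1)[C@@H](Br)c1ccc(OCc2ccccc2)c(OCc2ccccc2)c1 | intermediate
6 | 2,4,6-trihydroxybenzaldehyde | O=Cc1c(O)cc(O)cc1O | starting material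
7 | 2,4-bis(benzyloxy)-6-hydroxybenzaldehyde | O=Cc1c(O)cc(OCc2ccccc2)cc1OCc1ccccc1 | intermediate
8 | benzyl 2-[3,5-bis(benzyloxy)-2-formylphenoxy]-2-[3,4-bis(benzyloxy)phenyl]acetate (racemic, one enantiomer drawn) | O=C(OCc1ccccc1)[C@H](Oc1cc(OCc2ccccc2)cc(OCc2ccccc2)c1C=O)c1ccc(OCc2ccccc2)c(OCc2ccccc2)c1 | intermediate
9 | 2-[3,5-bis(benzyloxy)-2-(hydroxymethyl)phenoxy]-2-[3,4-bis(benzyloxy)phenyl]ethan-1-ol (racemic, one enantiomer drawn) | OC[C@H](Oc1cc(OCc2ccccc2)cc(OCc2ccccc2)c1CO)c1ccc(OCc2ccccc2)c(OCc2ccccc2)c1 | intermediate
10 | 2,4-bis(benzyloxy)-6-{1-[3,4-bis(benzyloxy)phenyl]-2-oxoethoxy}benzaldehyde (racemic, one enantiomer drawn) | O=C[C@H](Oc1cc(OCc2ccccc2)cc(OCc2ccccc2)c1C=O)c1ccc(OCc2ccccc2)c(OCc2ccccc2)c1 | intermediate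
11 | enaminol from the triazolylidene and the aromatic formyl group of 10 (not isolated; C=C geometry open) | OC(=C1N(c2c(F)c(F)c(F)c(F)c2F)N=C2CCCN12)c1c(OCc2ccccc2)cc(OCc2ccccc2)cc1O[C@@H](C=O)c1ccc(OCc2ccccc2)c(OCc2ccccc2)c1 | intermediate
12 | trans-5,7,3',4'-tetra-O-benzyltaxifolin, (2R*,3R*)-5,7-bis(benzyloxy)-2-[3,4-bis(benzyloxy)phenyl]-3-hydroxychroman-4-one (racemic, one enantiomer drawn) | O=C1[C@@H]([C@H](Oc2cc(OCc3ccccc3)cc(OCc3ccccc3)c21)c2ccc(OCc3ccccc3)c(OCc3ccccc3)c2)O | intermediate
13 | 5,7-bis(benzyloxy)-2-[3,4-bis(benzyloxy)phenyl]chromane-3,4-dione (not isolated; racemic, one enantiomer drawn) | O=C1C(=O)[C@H](Oc2cc(OCc3ccccc3)cc(OCc3ccccc3)c21)c2ccc(OCc3ccccc3)c(OCc3ccccc3)c2 | intermediate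
14 | 5,7,3',4'-tetra-O-benzylquercetin | O=c1c(O)c(-c2ccc(OCc3ccccc3)c(OCc3ccccc3)c2)oc2cc(OCc3ccccc3)cc(OCc3ccccc3)c12 | intermediate
15 | 3-O-acetyl-5,7,3',4'-tetra-O-benzylquercetin | CC(=O)Oc1c(-c2ccc(OCc3ccccc3)c(OCc3ccccc3)c2)oc2cc(OCc3ccccc3)cc(OCc3ccccc3)c2c1=O | intermediate
16 | quercetin 3-acetate | CC(=O)Oc1c(-c2ccc(O)c(O)c2)oc2cc(O)cc(O)c2c1=O | intermediate
17 | tris(pyridinium) salt of 18 (not isolated) | CC(=O)Oc1c(-c2ccc(OS(=O)(=O)[O-])c(OS(=O)(=O)[O-])c2)oc2cc(OS(=O)(=O)[O-])cc(O)c2c1=O.c1cc[nH+]cc1.c1cc[nH+]cc1.c1cc[nH+]cc1 | intermediate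
18 | target | CC(=O)Oc1c(-c2ccc(OS(=O)(=O)O)c(OS(=O)(=O)O)c2)oc2cc(OS(=O)(=O)O)cc(O)c2c1=O | target

**Count**

Total step count: 11.
Longest linear sequence: 10 steps (steps 1, 2 and 4–11, from 1); step 3 is the side branch.

**Steps most likely to fail**

1. Step 7 (bears the label). Enaminol formation at the electron-rich, doubly ortho-substituted aromatic aldehyde may be slow. The carbene may instead activate the aliphatic formyl group, with loss of the aryloxide, and the α-aryloxy aldehyde may decay by enolisation. The fallback sets out from 10 and joins the two formyl carbons reductively. SmI2 in THF with t-BuOH at −78 °C reduces the more easily reduced aromatic aldehyde to its ketyl, which has no α-leaving group. The ketyl then adds to the samarium-bound aliphatic aldehyde in a known intramolecular pinacol coupling. This makes the same C3–C4 bond and the same ring and should give 5,7,3',4'-tetra-O-benzylflavan-3,4-diol F1, with the diol expected cis from chelation. IBX in DMSO, which oxidises vicinal diols without glycol cleavage, then takes both carbinols to dione 13. The dione tautomerises, and the fallback comes back to the route at 14.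

2. Step 11. The second sulfation of the crowded, already anionic catechol may stall, and forcing it may let sulfation creep onto O5. The acetate or a sulfate may also hydrolyse during aqueous isolation of a very polar salt. The fallback sets out from 16 and installs masked sulfates. 2,2,2-Trichloroethyl chlorosulfate with Et3N in THF at 0 °C should give the target's 7,3',4'-tris(2,2,2-trichloroethyl) ester F2. This neutral triester can be freed of under- and over-sulfated material on silica gel. Zinc dust and ammonium formate in THF–MeCN then fragment the trichloroethyl groups under near-neutral conditions that spare the acetate. Cold H+ exchange brings the fallback back to the route at 18.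

3. Step 2. Proton exchange between the enolate and the more acidic product may lead to double bromination. Stray NBS may brominate the ring, and the electron-rich benzylic bromide may solvolyse before step 4. The fallback sets out from 3 and avoids any halide. Enolate hydroxylation (KHMDS, 2-(phenylsulfonyl)-3-phenyloxaziridine, THF, −78 °C) should give the storable benzyl 2-hydroxy-2-[3,4-bis(benzyloxy)phenyl]acetate F3. A Mitsunobu etherification with phenol 7 (PPh3, DIAD, THF, 0 °C to rt) forms O1–C2 under neutral conditions. This also removes the aldol risk of step 4, and the fallback comes back to the route at 8.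

**Further compounds**

F1 | step 7 | 5,7,3',4'-tetra-O-benzylflavan-3,4-diol (racemic; 2,3-trans-3,4-cis isomer drawn) | O[C@@H]1[C@@H]([C@H](Oc2cc(OCc3ccccc3)cc(OCc3ccccc3)c21)c2ccc(OCc3ccccc3)c(OCc3ccccc3)c2)O
F2 | step 11 | 7,3',4'-tris(2,2,2-trichloroethyl) ester of the target | CC(=O)Oc1c(-c2ccc(OS(=O)(=O)OCC(Cl)(Cl)Cl)c(OS(=O)(=O)OCC(Cl)(Cl)Cl)c2)oc2cc(OS(=O)(=O)OCC(Cl)(Cl)Cl)cc(O)c2c1=O
F3 | step 2 | benzyl 2-hydroxy-2-[3,4-bis(benzyloxy)phenyl]acetate (racemic, one enantiomer drawn) | O=C(OCc1ccccc1)[C@@H](O)c1ccc(OCc2ccccc2)c(OCc2ccccc2)c1
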